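(The numbers of this flask were chosen freely, and the outcome is calculated.)

Late in either flask the question is what stands when the additions stop, and each addition needs free E.

    X + E → X.E (k1 = 0.079 L mol⁻¹ s⁻¹)
    E + X.E → E.X.E (k2 = 0.13 L mol⁻¹ s⁻¹)
    E + E.X.E → G (k3 = 0.0035 L mol⁻¹ s⁻¹)
    G ⇌ J (K4 = 2.9, k4 = 7.0 × 10⁻⁴ s⁻¹)

common to all: X 44 mM; time 6.0 h

| flask | E |
|---|---|
| alder | 40.0 mM |
| larch | 48.0 mM |

- which of these there is most of at the end, counted by the X in it, alder (J / X / E.X.E / X.E)
- which of these there is most of at the end, counted by the X in it, larch (J / X / E.X.E / X.E)
- final amount of the leader among these, as a percentage of the X charged, in alder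
- final amount of the leader among these, as a percentage of the X charged, in larch

Suppose you end with no free E and ignore the third addition. Count in shares of the X charged. The shares of X, X.E and E.X.E add to one, while X.E plus two E.X.E equals the E charged over the X charged. Subtract, and X.E cancels: X minus E.X.E comes to 9.09% in alder and −9.09% in larch. Call this the lead L, the X charged less the E charged, over the X charged.

But the lead names a leader without giving its size. For that you need X.E. Dividing the first two rate laws removes E and time, and X.E then peaks at a share of s to the power −s/(s − 1), where s is the second constant over the first, 1.65 (a selectivity factor). That peak is 28.1%. Taking it as the X.E share, my reckoning gives X leading alder at 40.5%, and E.X.E leading larch at 40.5%. Any shortfall of X.E below its peak raises both X and E.X.E.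

Is there time, though? Near the end E decays in a pseudo-first-order way against the X and X.E around it, with a half-life of 3.83 min in alder, short against 6.0 h.

A second objection is the third addition, which takes E. Its rate against the second is 0.0269 times the ratio E.X.E over X.E, and that ratio climbs from nothing to its end value, so I use the mean of those two. This puts a share g in G and J together at 0.473% in alder and 0.786% in larch. Counting again, X minus E.X.E becomes L + 2g, which is 10.0% in alder and −7.52% in larch. Neither sign changes.

The forecast names X at 40.9% in alder and E.X.E at 40.2% in larch, on the ground that “E is fully consumed well before 6 h in both charges”. Its leaders are the ones I reckoned, but its two figures differ from mine.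

The flask gives X at 40.9% in alder and E.X.E at 40.2% in larch, as forecast. Free E in alder stands at 0% of its charge at the end, and E.X.E there is still 30.8% after 60.0 h. A neighbour like alder but charged with 24 mM of E has a lead of 45.5%, and it ends with X at 59.7% and E.X.E at 14.0%, a difference of 46 percentage points.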